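Dawn is asked at 4.0 min and winter at 12 min, while the earlier runs stop at 3.00 min, so winter lies further past the readings than dawn.

| flask | X | Q | G | remark | time |
|---|---|---|---|---|---|
| alder | 0.065 M | 0.50 equiv | 1 equiv | run made earlier |  |
| cedar | 0.066 M | 0.50 equiv | 1 equiv | run made earlier |  |
| oak | 0.082 M | 0.50 equiv | 1 equiv | run made earlier |  |
| dawn | 0.050 M | 0.500 equiv | 1.00 equiv |  | 4.0 min |
| winter | 0.080 M | 0.500 equiv | 1.00 equiv |  | 12 min |

| run | time / min | J / % | X / % |
|---|---|---|---|
| alder | 0.500 | 7.1 | 90.8 |
| alder | 1.00 | 11.8 | 85.1 |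
| alder | 1.50 | 14.5 | 81.9 |
| alder | 2.50 | 16.9 | 78.5 |
| alder | 3.00 | 16.7 | 78.9 |
| cedar | 0.500 | 8.4 | 89.4 |
| cedar | 1.00 | 12.1 | 84.3 |
| cedar | 1.50 | 15.4 | 81.5 |
| cedar | 2.50 | 16.9 | 78.7 |
| cedar | 3.00 | 17.9 | 79.2 |
| oak | 0.250 | 4.6 | 92.5 |
| oak | 0.417 | 8.3 | 89.1 |
| oak | 0.833 | 14.0 | 83.8 |
| oak | 1.33 | 17.1 | 78.6 |
| oak | 3.00 | 18.7 | 76.1 |

(standard deviation of a reading: 0.5 percentage points)

- a reading or a percentage of J counts all its forms, free or not
- where the amount of X changes, what is given in equivalents or mol% on it follows
- a reading of X is of its free form alone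

* the flask that ends with the higher amount of J, in percent of the X charged, or "neither" when 2 percentage points or less lies between them (dawn / winter / neither)
* final J, as a percentage of the X charged, in dawn
* final J, as a percentage of the X charged, in winter

We build the flask one process at a time, and first take X + Q ⇌ J by itself. Q is the limiting reagent and each J holds one Q, so this step has its ceiling at 50.0%, yet alder stands at 16.7% and oak at 18.7% at their last readings. From those last readings we take one number, averaged over the runs:

W = cJ / (cX · (cQ,charged − cJ)) = 10.0 M⁻¹

This is the hold W, which is J with its bound forms over free X and over the Q that charge minus J leaves. With j the share of J, q the equivalents of Q, x the share of free X and r = W · x · cX,charged, the definition reads j / (q − j) = r. Taking x as whole gives: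

dawn 16.7%, winter 22.2%

Next comes the second process. In alder, X and J add up to 95.6% at the last reading, so something holds X beside J, and free X reads 78.9% there. With the free X of the nearest run, alder for dawn and oak for winter, the numbers become:

dawn 14.2%, winter 18.9%

Each figure is lower than the one before it. The rest is whatever else takes Q, which is not read. W holds what had gone by the last readings, and no reading tests it later. We commit to 14.2% for dawn, and to 18.9% for winter with less trust, which puts winter higher.

The forecast, near these figures, gives 14.4% for dawn and 18.6% for winter, with winter ending higher, on the ground that “both flasks essentially finish”.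

The flasks give 15.2% in dawn and 14.7% in winter, so the answer is neither.

    X + Q ⇌ J (K = 13.0 M⁻¹, k = 0.110 M⁻¹ s⁻¹)
    G + Q ⇌ D (K = 34.0 M⁻¹, k = 0.0100 M⁻¹ s⁻¹)
    2 Q → E (k = 0.0350 M⁻¹ s⁻¹)
    X + J ⇌ L, settled at all times (K = 5.10 M⁻¹)

Put into W, dawn at its end gives 10.6 M⁻¹, and a neighbour of dawn charged with 0.085 M of X gives 9.91 M⁻¹ at 4.00 min, with J at 19.5%. Winter at 12 min gives 6.36 M⁻¹. Just after the start of dawn, Q went into J at 3.1 times the rate at which it went into E, counting the forward rate of the reversible step alone. At the end of winter, free Q stood at 23.9% of its charge, where charge minus J leaves 70.6%.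

All runs come from a simulation for an exercise; the scatter is artificial.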